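Everything rests on cutting the C3–C4 bond of ring A. The key step exploits the C4 gem-dimethyl carbon next to the C3 carbinol in ring A: a tertiary C4 radical, made by hydrogen-atom transfer to an isopropenyl group on C5, adds to a C3 aldehyde and closes ring A in one operation, setting the 3β-hydroxyl and delivering the trans-decalin. Its precursor is a ring B cyclohexane from (1R,5R)-verbenone carrying the C5 isopropenyl group, a C10 methyl and propanal arm, a C8 dioxolane and a C9 methyl propanoate arm. The C13–C18 ring comes from (R)-carvone and is joined through C12–C13 by an Ireland–Claisen rearrangement.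

Key step: step 6

Atom labels: target numbering throughout (decalin C1–C10, linker C11–C12, cyclohexene C13–C18); in the pinane compounds verbenone C1, C2, C3, C4, C5, C6, C7 correspond to C7, C8, C9, C10, C5, C4, C6.
Remark on the chemistry: the C9 arm is carried as a methyl ester, because the Lewis-acidic acetolysis of step 2 would cleave a tert-butyl ester and the acid must later be freed by saponification beside an exocyclic alkene and a silyl ether.
Remark on the chemistry: on the carvone side the enone is epoxidised before the acrylate is added, because the cross-conjugated enolate of a carvone would otherwise go on to a second, intramolecular Michael addition (bicyclo[2.2.2]octanone); the epoxide is needed for the oxygen transposition in any case.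

**Ring A/B half (steps 1–10)**

Step 1
Reactants: 1 (1R,5R)-(+)-verbenone; 2 (3-bromopropoxy)(tert-butyl)dimethylsilane; 3 methyl acrylate
Product: 6 bicyclic keto ester, via Grignard reagent 4 (not isolated), via bromomagnesium enolate 5 (not isolated)
Conditions: 2, Mg, THF, 40 °C; then CuBr·SMe2 (20 mol %), 1, THF, −40 °C; then 3, −78 → 0 °C; sat. NH4Cl
Reagents that add atoms: none
Why: Copper-catalysed conjugate addition of the Grignard reagent followed by Michael trapping of the enolate (three-component coupling) should work because the cuprate attacks C10 from the face opposite the gem-dimethyl bridge, which sets the C10 quaternary centre with its methyl syn to the bridge, while the acrylate is taken up at C9 from the same open face, a centre that step 3 equilibrates.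

Step 2
Reactants: 6 bicyclic keto ester
Product: 7 ring B enol acetate with acetoxypropyl arm
Conditions: Zn(OAc)2, BF3·OEt2, Ac2O, 0 °C → rt
Reagents that add atoms: acetic anhydride, CC(=O)OC(C)=O
Why: In this Lewis-acid cyclobutane fragmentation of a pinanone, activation of the C8 carbonyl lets the strained C7–C4 bond ionise to the tertiary C4 cation, which loses a methyl proton to give the C5 isopropenyl group while the enolate is captured as the C7=C8 enol acetate and the primary silyl ether is acetolysed by BF3·OEt2/Ac2O, C5 and C10 being untouched.

Step 3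
Reactants: 7 ring B enol acetate with acetoxypropyl arm
Product: 9 ring B hydroxy ketone, via C9-epimeric hydroxy ketone 8 (not isolated)
Conditions: NaOMe (0.3 equiv), MeOH, rt
Reagents that add atoms: none
Why: Base-catalysed methanolysis (transesterification) should remove both acetates, and the liberated C8 ketone should then epimerise at C9 through its enolate to the thermodynamically preferred isomer, in which the C9 arm is equatorial and cis to the C10 methyl group.

Step 4
Reactants: 9 ring B hydroxy ketone
Product: 10 ring B ketal alcohol
Conditions: HOCH2CH2OH, PPTS (cat.), benzene, reflux (Dean–Stark)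
Reagents that add atoms: ethylene glycol, OCCO
Why: Acid-catalysed ketalisation with azeotropic removal of water should protect the C8 carbonyl as the 1,3-dioxolane and thereby lock the C9 configuration, no stereocentre being formed.

Step 5
Reactants: 10 ring B ketal alcohol
Product: 11 ring B ketal aldehyde (key-step precursor)
Conditions: TEMPO (cat.), PhI(OAc)2, CH2Cl2, rt
Reagents that add atoms: none
Why: TEMPO-catalysed oxidation is selective for the primary alcohol and stops at the aldehyde, and the ketal, the ester and the isopropenyl group should not react.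

Step 6
Reactants: 11 ring B ketal aldehyde
Product: 12 decalin ketal alcohol (key-step product)
Conditions: Fe(acac)3 (30 mol %), PhSiH3 (3 equiv), EtOH, 60 °C, high dilution
Reagents that add atoms: none
Why: An iron hydride formed from Fe(acac)3 (trivalent iron) and PhSiH3 should transfer a hydrogen atom to the terminal CH2 of the C5 isopropenyl group, and the nucleophilic tertiary C4 radical then adds to the aldehyde carbon C3, the alkoxy radical being reduced by divalent iron to the alkoxide before it can fragment back. The closest known reaction type is the iron-hydride-initiated reductive radical cyclisation of alkenes onto ketones, supported by tin-hydride radical cyclisations onto aldehydes. Ring A is closed in the 6-exo-trig mode through a chair transition state. The only new stereocentre, C3, is controlled by that chair, in which the C–O bond lies equatorial (3β) and so avoids the syn-axial hydrogens at C1 and C5. The trans ring fusion is not created here but inherited from the trans C5 isopropenyl and C10 arm. The step needs hydrogen-atom transfer to one alkene and radical attack on the aldehyde only, which the substrate secures by holding a single alkene, a ketal at C8 and an ester that is inert to alkyl radicals.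

Step 7
Reactants: 12 decalin ketal alcohol
Product: 13 decalin ketal silyl ether
Conditions: TBSOTf, 2,6-lutidine, CH2Cl2, 0 °C
Reagents that add atoms: tert-butyldimethylsilyl triflate, CC(C)(C)[Si](C)(C)OS(=O)(=O)C(F)(F)F
Why: Silylation of the hindered equatorial C3 hydroxyl with a silyl triflate and a hindered pyridine base is a standard protection that should leave the ketal and the ester intact.

Step 8
Reactants: 13 decalin ketal silyl ether
Product: 14 decalin C8 ketone
Conditions: 1 M HCl, THF, rt
Reagents that add atoms: water, O
Why: Mild aqueous acid should hydrolyse the dioxolane of the hindered C8 ketone much faster than it cleaves the neopentyl secondary silyl ether, and C9 stays in its thermodynamic configuration.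

Step 9
Reactants: 14 decalin C8 ketone
Product: 15 decalin methylene ester
Conditions: Ph3PCH3Br, NaN(SiMe3)2, THF, 0 °C → rt
Reagents that add atoms: methyltriphenylphosphonium bromide, C[P+](c1ccccc1)(c1ccccc1)c1ccccc1.[Br-]
Why: Wittig methylenation should convert the C8 ketone into the exocyclic alkene because the non-stabilised ylide reacts with a ketone far faster than with a methyl ester, and the equatorial C9 arm is already the stable epimer under the basic conditions.

Step 10
Reactants: 15 decalin methylene ester
Product: 16 decalin propanoic acid
Conditions: LiOH·H2O, THF/MeOH/H2O, rt; then 1 M HCl to pH 3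
Reagents that add atoms: lithium hydroxide, [Li+].[OH-]
Why: Saponification of the unhindered methyl ester should give the acid without touching the silyl ether or the alkene.

**Cyclohexene half (steps 11–14)**

Step 11
Reactants: 17 (R)-(−)-carvone
Product: 18 6-methylcarvone
Conditions: LiN(iPr)2, THF, −78 °C; MeI, −78 → 0 °C
Reagents that add atoms: iodomethane, CI
Why: Kinetic deprotonation at the alpha-prime carbon C18 gives the cross-conjugated enolate, whose alkylation with MeI occurs mainly anti to the C17 isopropenyl group, a configuration that does not matter because C18 is enolised again in step 13.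

Step 12
Reactants: 18 6-methylcarvone
Product: 19 epoxy ketone
Conditions: H2O2 (30% aq), NaOH (cat.), MeOH, 0 °C
Reagents that add atoms: hydrogen peroxide, OO
Why: Nucleophilic (Weitz–Scheffer) epoxidation attacks only the enone double bond, hydroperoxide adding axially to C15 on the face opposite the C17 isopropenyl group, so that the C14–C15 oxirane should form trans to isopropenyl.

Step 13
Reactants: 19 epoxy ketone; 3 methyl acrylate
Product: 20 epoxy keto ester
Conditions: KOtBu (0.1 equiv), t-BuOH/THF, 0 °C
Reagents that add atoms: none
Why: Base-catalysed Michael addition from the only enolisable position, C18, should build the quaternary centre with the acceptor approaching anti to the adjacent C17 isopropenyl group, which leaves the C18 methyl cis to it, and with the enone masked as the epoxide the adduct has no internal acceptor for a second Michael addition.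

Step 14
Reactants: 20 epoxy keto ester
Product: 23 allylic alcohol, via epoxy hydrazone 21 (not isolated), via alkenyldiazene 22 (not isolated)
Conditions: N2H4·H2O, AcOH (cat.), MeOH, 0 °C → rt
Reagents that add atoms: none
Why: In the Wharton transposition the hydrazone of the epoxy ketone opens to the alkenyldiazene, which loses N2 to leave the C13=C14 alkene and the C15 alcohol, whose C–O bond is never broken and therefore stays trans to the C17 isopropenyl group.

**Union and endgame (steps 15–18)**

Step 15
Reactants: 16 decalin propanoic acid; 23 allylic alcohol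
Product: 24 allylic ester
Conditions: PPh3, DIAD, THF, 0 °C → rt
Reagents that add atoms: none
Why: Mitsunobu esterification activates the unhindered allylic alcohol, and the carboxylate should displace it by SN2 with inversion at C15, which places the acyloxy group cis to the C17 isopropenyl group as the rearrangement requires.

Step 16
Reactants: 24 allylic ester
Product: 27 C12 carboxylic acid, via bis(silyl ketene acetal) 25 (not isolated), via silyl ester 26 (not isolated)
Conditions: LiN(iPr)2 (2.5 equiv), TMSCl/Et3N, THF, −78 → 65 °C; then 1 M HCl
Reagents that add atoms: none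
Why: In the Ireland–Claisen rearrangement both esters are converted into silyl ketene acetals, the allylic one undergoes the suprafacial [3,3] shift that should form the C12–C13 bond on the ring face that carried the C15 oxygen (cis to the C18 methyl group) and move the alkene to C14=C15, and acidic work-up returns the side-chain methyl ester and the free acid as inconsequential C12 epimers.

Step 17
Reactants: 27 C12 carboxylic acid
Product: 29 methyl lansiolate silyl ether, via thiohydroxamate ester 28 (not isolated)
Conditions: N-hydroxypyridine-2-thione, DCC, DMAP (cat.), CH2Cl2, rt, dark; then t-BuSH, hν (tungsten lamp), rt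
Reagents that add atoms: none
Why: In the Barton reductive decarboxylation the thiohydroxamate ester fragments under light to the secondary C12 radical, which should abstract hydrogen from the thiol faster than it can add to an alkene, erasing the C12 stereocentre while C13 is untouched.

Step 18
Reactants: 29 methyl lansiolate silyl ether
Product: 30 methyl lansiolate
Conditions: HF·pyridine, pyridine, THF, 0 °C → rt
Reagents that add atoms: none
Why: Buffered fluoride desilylation should cleave the hindered C3 silyl ether while sparing the methyl ester and the three alkenes, giving the target.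

**Compound list**

1 | (1R,5R)-(+)-verbenone | CC2(C)[C@@H]1C[C@H]2C(=O)C=C1C | starting material
2 | (3-bromopropoxy)(tert-butyl)dimethylsilane | BrCCCO[Si](C)(C)C(C)(C)C | starting material
3 | methyl acrylate | C=CC(=O)OC | starting material
4 | [3-(tert-butyldimethylsilyloxy)propyl]magnesium bromide (not isolated) | Br[Mg]CCCO[Si](C)(C)C(C)(C)C | intermediate
5 | bromomagnesium enolate of the conjugate adduct, new silyloxypropyl chain on C10 anti to the gem-dimethyl bridge (not isolated) | CC2(C)[C@@H]1C[C@H]2C(O[Mg]Br)=C[C@@]1(C)CCCO[Si](C)(C)C(C)(C)C | intermediate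
6 | methyl 3-[4-(3-tert-butyldimethylsilyloxypropyl)-4,6,6-trimethyl-2-oxobicyclo[3.1.1]heptan-3-yl]propanoate; bridgeheads as in 1; silyloxypropyl chain and propanoate arm both anti to the gem-dimethyl bridge (kinetic C9 epimer) | CC2(C)[C@@H]1C[C@H]2C(=O)[C@@H](CCC(=O)OC)[C@@]1(C)CCCO[Si](C)(C)C(C)(C)C | intermediate
7 | ring B enol acetate: C7=C8 enol acetate, C5 isopropenyl, C10 methyl cis to isopropenyl, C10 3-acetoxypropyl arm trans to it, C9 methyl propanoate arm cis to the C10 arm | C=C(C)[C@@H]1CC=C(OC(C)=O)[C@@H](CCC(=O)OC)[C@@]1(C)CCCOC(C)=O | intermediate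
8 | C9 epimer of 9, propanoate arm trans to the C10 methyl (not isolated) | C=C(C)[C@@H]1CCC(=O)[C@@H](CCC(=O)OC)[C@@]1(C)CCCO | intermediate
9 | methyl 3-[2-(3-hydroxypropyl)-2-methyl-6-oxo-3-(prop-1-en-2-yl)cyclohexyl]propanoate; C5 isopropenyl, C10 methyl and C9 arm mutually cis, C10 hydroxypropyl arm trans to them | C=C(C)[C@@H]1CCC(=O)[C@H](CCC(=O)OC)[C@@]1(C)CCCO | intermediate
10 | C8 ethylene ketal of 9 | C=C(C)[C@@H]1CCC2(OCCO2)[C@H](CCC(=O)OC)[C@@]1(C)CCCO | intermediate
11 | key-step precursor: ring B monocycle with C5 isopropenyl, C10 methyl and 3-oxopropyl arm, C8 ethylene ketal, C9 methyl propanoate arm (stereochemistry as 10) | C=C(C)[C@@H]1CCC2(OCCO2)[C@H](CCC(=O)OC)[C@@]1(C)CCC=O | intermediate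
12 | key-step product: trans-decalin with 3β-hydroxyl, 4,4-dimethyl, 5α-H, C8 ethylene ketal, 9α-H with β methyl propanoate arm, 10β-methyl | COC(=O)CC[C@H]1C2(OCCO2)CC[C@H]3C(C)(C)[C@@H](O)CC[C@]13C | intermediate
13 | 3β-O-tert-butyldimethylsilyl ether of 12 | COC(=O)CC[C@H]1C2(OCCO2)CC[C@H]3C(C)(C)[C@@H](O[Si](C)(C)C(C)(C)C)CC[C@]13C | intermediate
14 | C8 ketone from 13 | COC(=O)CC[C@H]1C(=O)CC[C@H]2C(C)(C)[C@@H](O[Si](C)(C)C(C)(C)C)CC[C@]12C | intermediate
15 | C8 exocyclic methylene ester from 14 | COC(=O)CC[C@H]1C(=C)CC[C@H]2C(C)(C)[C@@H](O[Si](C)(C)C(C)(C)C)CC[C@]12C | intermediate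
16 | 3-[3β-(tert-butyldimethylsilyloxy)-4,4,10β-trimethyl-8-methylene-trans-decalin-9β-yl]propanoic acid | OC(=O)CC[C@H]1C(=C)CC[C@H]2C(C)(C)[C@@H](O[Si](C)(C)C(C)(C)C)CC[C@]12C | intermediate
17 | (R)-(−)-carvone | C=C(C)[C@@H]1CC=C(C)C(=O)C1 | starting material
18 | 6-methylcarvone, C18 methyl mainly trans to the C17 isopropenyl (epimers at C18) | C=C(C)[C@@H]1CC=C(C)C(=O)[C@H]1C | intermediate
19 | C14–C15 epoxide of 18, oxirane trans to the C17 isopropenyl | C=C(C)[C@@H]1C[C@H]2O[C@@]2(C)C(=O)[C@H]1C | intermediate
20 | epoxy keto ester: C13 ketone, C18 methyl cis and C18 CH2CH2CO2Me trans to the C17 isopropenyl, oxirane trans to isopropenyl | C=C(C)[C@@H]1C[C@H]2O[C@@]2(C)C(=O)[C@@]1(C)CCC(=O)OC | intermediate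
21 | hydrazone of 20 (not isolated) | C=C(C)[C@@H]1C[C@H]2O[C@@]2(C)C(=NN)[C@@]1(C)CCC(=O)OC | intermediate
22 | alkenyldiazene with C15 hydroxyl (not isolated) | C=C(C)[C@@H]1C[C@@H](O)C(C)=C(N=N)[C@@]1(C)CCC(=O)OC | intermediate
23 | allylic alcohol: C13=C14, C15 hydroxyl trans to the C17 isopropenyl, C18 methyl cis and C18 methyl propanoate chain trans to isopropenyl | C=C(C)[C@@H]1C[C@@H](O)C(C)=C[C@@]1(C)CCC(=O)OC | intermediate
24 | ester of 16 with 23, inverted at C15 (acyloxy cis to the C17 isopropenyl) | C=C(C)[C@@H]1C[C@H](OC(=O)CC[C@H]2C(=C)CC[C@H]3C(C)(C)[C@@H](O[Si](C)(C)C(C)(C)C)CC[C@]23C)C(C)=C[C@@]1(C)CCC(=O)OC | intermediate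
25 | bis(trimethylsilyl ketene acetal) of 24 (not isolated) | C=C(C)[C@@H]1C[C@H](OC(O[Si](C)(C)C)=CC[C@H]2C(=C)CC[C@H]3C(C)(C)[C@@H](O[Si](C)(C)C(C)(C)C)CC[C@]23C)C(C)=C[C@@]1(C)CC=C(OC)O[Si](C)(C)C | intermediate
26 | rearranged trimethylsilyl ester, side chain still a ketene acetal (not isolated) | C=C(C)[C@@H]1CC=C(C)[C@H](C(C[C@H]2C(=C)CC[C@H]3C(C)(C)[C@@H](O[Si](C)(C)C(C)(C)C)CC[C@]23C)C(=O)O[Si](C)(C)C)[C@@]1(C)CC=C(OC)O[Si](C)(C)C | intermediate
27 | C12 carboxylic acid (C12 epimers): C12–C13 bond in place, C13 substituent cis to the C18 methyl and C17 isopropenyl, alkene C14=C15 | C=C(C)[C@@H]1CC=C(C)[C@H](C(C[C@H]2C(=C)CC[C@H]3C(C)(C)[C@@H](O[Si](C)(C)C(C)(C)C)CC[C@]23C)C(=O)O)[C@@]1(C)CCC(=O)OC | intermediate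
28 | N-acyloxypyridine-2-thione ester of 27 (not isolated) | C=C(C)[C@@H]1CC=C(C)[C@H](C(C[C@H]2C(=C)CC[C@H]3C(C)(C)[C@@H](O[Si](C)(C)C(C)(C)C)CC[C@]23C)C(=O)ON2C=CC=CC2=S)[C@@]1(C)CCC(=O)OC | intermediate
29 | 3-O-tert-butyldimethylsilyl methyl lansiolate | C=C(C)[C@@H]1CC=C(C)[C@H](CC[C@H]2C(=C)CC[C@H]3C(C)(C)[C@@H](O[Si](C)(C)C(C)(C)C)CC[C@]23C)[C@@]1(C)CCC(=O)OC | intermediate
30 | methyl lansiolate | C=C(C)[C@@H]1CC=C(C)[C@H](CC[C@H]2C(=C)CC[C@H]3C(C)(C)[C@@H](O)CC[C@]23C)[C@@]1(C)CCC(=O)OC | target

Total step count: 18.
Longest linear sequence: 14 steps (steps 1–10, then 15–18, from verbenone 1).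

**Steps most likely to fail**

1. Step 6. The addition of the tertiary radical to the aldehyde is reversible. The alkoxy radical may fragment back faster than it is reduced, so that plain hydrogenation of the isopropenyl group or reduction of the aldehyde could win. The fallback forms the same bond by a tin-hydride chain, in which the alkoxy radical is trapped at once by hydrogen transfer from the stannane. It sets out from ketal alcohol 10. Markovnikov addition of anhydrous HCl (HCl in dioxane, CH2Cl2, −20 °C) to the isopropenyl group should give the tertiary chloride F1. Oxidation with TEMPO/PhI(OAc)2 should give the chloro aldehyde F2. Slow addition of Bu3SnH and AIBN in benzene at 80 °C generates the C4 radical, which cyclises 6-exo onto the aldehyde (classical tin-hydride radical cyclisation onto an aldehyde). The fallback comes back to the route at 12.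

2. Step 14. Hydrazone formation at a carbonyl flanked by two fully substituted carbons may be slow, and forcing it invites hydrazinolysis of the methyl ester. The fallback replaces the hydrazone by a radical deoxygenation and carries the side chain as a nitrile, which can neither lactonise onto a C13 hydroxyl nor react with the reagents. It sets out from epoxy ketone 19. Base-catalysed cyanoethylation with acrylonitrile (KOtBu cat., t-BuOH/THF) should give the cyanoethyl epoxy ketone F3. NaBH4 in MeOH should reduce it to the epoxy alcohol F4 (either C13 epimer serves). Phenyl chlorothionoformate with pyridine and DMAP should give the phenyl thionocarbonate F5. Bu3SnH/AIBN then generates the C13 radical, which opens the oxirane to the allyloxy radical and gives the hydroxy nitrile F6 with the C15–O bond retained. Reduction with iBu2AlH at −78 °C and hydrolysis should give the hydroxy aldehyde F7. I2/KOH in MeOH oxidises the aldehyde to the methyl ester, and the fallback comes back to the route at 23.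

3. Step 1. The hindered enolate next to the new quaternary centre may add sluggishly to the acrylate, so that oligomerisation of the acceptor or further addition of the adduct enolate competes. The fallback brings in the C9 arm in two stages through an exocyclic enone. It sets out from verbenone 1 and Grignard reagent 4 and forms enolate 5 as before. Trapping 5 with dimethylmethyleneiminium iodide should give the Mannich base F8. Quaternisation with MeI and elimination with NaHCO3 should give the methylene ketone F9. Mukaiyama–Michael addition of 1-methoxy-1-(trimethylsilyloxy)ethene under LiClO4 catalysis should give the silyl enol ether F10. Mild aqueous acid work-up returns the ketone, and the fallback comes back to the route at 6 (as C9 epimers, which step 3 equilibrates).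

Further compounds
F1 | step 6 | tertiary chloride: 10 with the isopropenyl group converted into 2-chloropropan-2-yl | CC(C)(Cl)[C@@H]1CCC2(OCCO2)[C@H](CCC(=O)OC)[C@@]1(C)CCCO
F2 | step 6 | chloro aldehyde: 11 with 2-chloropropan-2-yl in place of isopropenyl | CC(C)(Cl)[C@@H]1CCC2(OCCO2)[C@H](CCC(=O)OC)[C@@]1(C)CCC=O
F3 | step 14 | cyanoethyl epoxy ketone: 20 with CH2CH2CN in place of CH2CH2CO2Me | C=C(C)[C@@H]1C[C@H]2O[C@@]2(C)C(=O)[C@@]1(C)CCC#N
F4 | step 14 | epoxy alcohol: C13 carbinol from F3 (C13 epimers) | C=C(C)[C@@H]1C[C@H]2O[C@@]2(C)C(O)[C@@]1(C)CCC#N
F5 | step 14 | O-phenyl thionocarbonate of F4 | C=C(C)[C@@H]1C[C@H]2O[C@@]2(C)C(OC(=S)Oc2ccccc2)[C@@]1(C)CCC#N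
F6 | step 14 | hydroxy nitrile: 23 with CH2CH2CN in place of CH2CH2CO2Me | C=C(C)[C@@H]1C[C@@H](O)C(C)=C[C@@]1(C)CCC#N
F7 | step 14 | hydroxy aldehyde: 23 with CH2CH2CHO in place of CH2CH2CO2Me | C=C(C)[C@@H]1C[C@@H](O)C(C)=C[C@@]1(C)CCC=O
F8 | step 1 | Mannich base: conjugate adduct with CH2NMe2 on C9, anti to the gem-dimethyl bridge | CC2(C)[C@@H]1C[C@H]2C(=O)[C@@H](CN(C)C)[C@@]1(C)CCCO[Si](C)(C)C(C)(C)C
F9 | step 1 | methylene ketone: conjugate adduct with exocyclic CH2 on C9 | CC2(C)[C@@H]1C[C@H]2C(=O)C(=C)[C@@]1(C)CCCO[Si](C)(C)C(C)(C)C
F10 | step 1 | trimethylsilyl enol ether (C8=C9) of 6 | CC2(C)[C@@H]1C[C@H]2C(O[Si](C)(C)C)=C(CCC(=O)OC)[C@@]1(C)CCCO[Si](C)(C)C(C)(C)C
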